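Amounts first. Both earlier runs charged less coupling partner than substrate, 0.53 equiv at noon and 0.79 equiv in autumn. The new flask charges 1.05 equiv, more partner than substrate, so there substrate is the limiting reagent. On free catalyst, substrate becomes open intermediate, which binds free catalyst as catalyst intermediate; coupling partner turns that into target and frees the catalyst. Target exchanges with its isomer, partner with a dormant form, and impurity converts free catalyst to spent catalyst.

| flask | substrate | coupling partner | free catalyst | impurity | remark | time |
|---|---|---|---|---|---|---|
| noon | 0.010 M | 0.53 equiv | 15 mol% | 0.76 mM | run made earlier |  |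
| autumn | 0.010 M | 0.79 equiv | 15 mol% | 0.76 mM | run made earlier |  |
| flask | 0.010 M | 1.05 equiv | 15 mol% | 0.76 mM |  | 12 h |

- noon (time / h: isomer of the product / %, target / %, substrate / %): 1.33: 12.4, 17.6, 1.6; 2.50: 18.3, 22.6, 0.7; 4.00: 21.1, 26.2, 0; 5.00: 22.0, 27.0, 0; 6.00: 21.6, 29.0, 0.9; 8.00: 23.7, 30.6, 0.2
- autumn (time / h: isomer of the product / %, target / %, substrate / %): 1.33: 16.9, 23.9, 2.1; 2.50: 25.9, 33.0, 0; 4.00: 28.5, 39.1, 1.1; 5.00: 29.9, 39.9, 0.3; 6.00: 33.0, 40.1, 0; 8.00: 34.0, 43.0, 0

(standard deviation of a reading: 1 percentage point)

* ratio of isomer of the product to target at 5.0 min
* ratio of isomer of the product to target at 1.0 h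
* ratio of isomer of the product to target at 12 h
* which of isomer of the product and target there is more of at 12 h

- reactions considered so far: substrate + free catalyst -> free catalyst + open intermediate; free catalyst + open intermediate <-> catalyst intermediate; coupling partner + catalyst intermediate -> free catalyst + target; coupling partner <-> dormant form; target <-> isomer of the product; free catalyst + impurity -> spent catalyst

The balance of the smaller charge comes first. Target plus isomer reads 54.3% in the noon run at 8.00 h and 77.0% in the autumn run, close to the partner charged in each. In the new flask, the substrate charged must stand as substrate, open intermediate, catalyst intermediate, target or isomer, so the whole charge is the ceiling for target plus isomer. How that sum divides is what is asked. The last readings of both runs, pooled, give isomer to target of 0.784, hence 0.561 as target's share, target divided by target plus isomer.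

But target keeps arriving, so this split might still be moving. The pooled ratio answers that: 0.706 at 1.33 h, 0.795 at 2.50 h, then level as far as readings with a scatter of 1 percentage point can show, while the products go on growing. More partner might shift it, yet noon alone reads 0.775 and autumn 0.791. This reckoning therefore commits to 0.784 at 12 h, with target ahead and an estimated target ceiling of 56.1%. No reading precedes 1.33 h, so for 1.0 h and 5.0 min it offers a lower ratio without a figure.

The forecast agrees at the end, holding that “target and isomer equilibrate”: 0.78 at 12 h, between 0.74 and 0.82, with target ahead. Earlier it gives 0.66 at 1.0 h and 0.1 at 5.0 min, the latter between 0.03 and 0.3.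

The flask gives 0.165 at 5.0 min, above the forecast's figure yet inside its range, then 0.693 at 1.0 h and 0.789 at 12 h, with 53.1% target against 41.9% isomer.

    substrate + free catalyst → free catalyst + open intermediate (k = 95.0 L mol⁻¹ min⁻¹)
    free catalyst + open intermediate ⇌ catalyst intermediate (K = 32.0 L mol⁻¹, k = 500 L mol⁻¹ min⁻¹)
    coupling partner + catalyst intermediate → free catalyst + target (k = 290 L mol⁻¹ min⁻¹)
    coupling partner ⇌ dormant form (K = 2.40, k = 0.380 min⁻¹)
    target ⇌ isomer of the product (K = 0.790, k = 0.0860 min⁻¹)
    free catalyst + impurity → spent catalyst (k = 3000 L mol⁻¹ min⁻¹)

At 12 h the balance of the flask leaves 4.91% of the substrate charged as open intermediate and 0.114% as catalyst intermediate, and the share applied to the remainder gives 53.2% of target. The neighbouring flask with 9 mol% of free catalyst, otherwise the same recipe, shows the ratio 0.786 at 12 h but keeps 30.9% as open intermediate. The same reckoning, taking off its catalyst intermediate and remaining substrate as well, gives 38.7% of target there, and that flask holds 38.6%.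

The runs stem from a simulated flask from invented constants.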